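**Strategy.** The route rests on closing the cyclopentane (ring C) across its only unfunctionalised bond, C-1′–C-2′ (CH2–CH2; locants as in the name of 20), by a rhodium-catalysed [2+2+1] cycloaddition. The exocyclic methylene of diene 7 supplies C-2′ and the spiro carbon C-3′, propyne supplies C-1′ and C-9a′ with its methyl, and CO supplies C-3a′. One operation closes ring C, forms three C–C bonds and sets the spiro centre anti to the cyclohexene methyl. The step exploits that C-3a′ is the only heteroatom-bearing carbon of ring C and that C-9a′ is methylated, so ring C maps onto CO plus propyne. The resulting enone then guides the chroman annulation and late diformylation.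

Key step: step 5

Assumption: (S)-(−)-pulegone is taken as the commercial source of the methyl-bearing stereocentre, and every later stereocentre is derived from it by substrate control.

Step 1
Reactants: 1 (S)-pulegone [(5S)-5-methyl-2-(propan-2-ylidene)cyclohexan-1-one]
Product: 2 (5S,6S)-6-[(dimethylamino)methyl]-5-methyl-2-(propan-2-ylidene)cyclohexan-1-one
Conditions: LiN(i-Pr)2, THF, −78 °C; then Me2N=CH2+ I−, −78 °C → rt
Reagents that add atoms: N,N-dimethylmethyleneiminium iodide (Eschenmoser's salt), C=[N+](C)C.[I-]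
Why: Kinetic α′-deprotonation of the cross-conjugated enone and Mannich-type aminomethylation of the enolate should install the future C-2′ carbon trans to the methyl group; this new centre is flattened in step 4, so its configuration is of no consequence.

Step 2
Reactants: 2 (5S,6S)-6-[(dimethylamino)methyl]-5-methyl-2-(propan-2-ylidene)cyclohexan-1-one
Product: 4 (5S,6S)-6-[(dimethylamino)methyl]-5-methyl-2-(propan-2-yl)cyclohex-1-en-1-yl trifluoromethanesulfonate, via lithium enolate 3 (not isolated)
Conditions: Li, NH3 (l), t-BuOH (1 equiv), THF, −78 °C; NH3 evaporated; then PhNTf2, THF, −78 °C → rt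
Reagents that add atoms: N-phenylbis(trifluoromethanesulfonimide), O=S(=O)(N(c1ccccc1)S(=O)(=O)C(F)(F)F)C(F)(F)F
Why: Dissolving-metal (Birch-type) reduction of the enone should put hydrogen on the isopropylidene carbon and give the tetrasubstituted lithium enolate regiospecifically, which is trapped on oxygen by enolate triflation; no new stereocentre remains.

Step 3
Reactants: 4 (5S,6S)-6-[(dimethylamino)methyl]-5-methyl-2-(propan-2-yl)cyclohex-1-en-1-yl trifluoromethanesulfonate
Product: 5 N,N-dimethyl-1-[(1R,6S)-6-methyl-3-(propan-2-yl)cyclohex-2-en-1-yl]methanamine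
Conditions: Pd(OAc)2 (5 mol %), PPh3, HCO2H, n-Bu3N, DMF, 60 °C
Reagents that add atoms: none
Why: Formate reduction of the enol triflate catalysed by zerovalent palladium (oxidative addition, decarboxylation of formate, C–H reductive elimination) should replace OTf by H without moving the double bond or touching the amine.

Step 4
Reactants: 5 N,N-dimethyl-1-[(1R,6S)-6-methyl-3-(propan-2-yl)cyclohex-2-en-1-yl]methanamine
Product: 7 (4S)-4-methyl-3-methylidene-1-(propan-2-yl)cyclohex-1-ene, via amine N-oxide 6 (not isolated)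
Conditions: m-CPBA (1.0 equiv), CH2Cl2, −20 °C; then toluene, 110 °C
Reagents that add atoms: none
Why: Chemoselective N-oxidation followed by thermal syn-elimination (Cope elimination), in which the ring C–H is the only β-hydrogen, should give the exocyclic methylene and thus the s-trans diene without acid or base that could touch C-4.

Step 5
Reactants: 7 (4S)-4-methyl-3-methylidene-1-(propan-2-yl)cyclohex-1-ene; 8 propyne
Product: 9 (5R,10S)-2,10-dimethyl-7-(propan-2-yl)spiro[4.5]deca-2,6-dien-1-one
Conditions: [RhCl(CO)2]2 (5 mol %), CO (1 atm), propyne (excess), ClCH2CH2Cl, 60 °C, sealed vessel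
Reagents that add atoms: carbon monoxide, [C-]#[O+]
Why: Proposed new method: Monovalent rhodium should couple the alkyne with the terminal CH2 of the diene by oxidative cyclisation, forming the C-3–C-4 bond of 9 (C-1′–C-2′ of 20) and a rhodacyclopentene whose Rh–C(spiro) bond is stabilised as an η3-allyl with the ring alkene; CO insertion and reductive elimination at that allyl terminus then give the cyclopentenone. The closest known reaction type is the rhodium-catalysed intermolecular [2+2+1] (dienyl Pauson–Khand) reaction of acyclic 1,3-dienes with alkynes and CO, which likewise places the alkenyl-bearing quaternary carbon beside the carbonyl; it has not been shown on a semicyclic diene locked s-trans or with a gaseous terminal alkyne. Ring C is closed in a formal [2+2+1] mode, the C-3–C-4 bond first and the two acyl bonds last. The spiro centre C-5 is controlled by C-10: allylic strain holds the C-10 methyl pseudoaxial over one face of the methylene, so metal and alkyne should add to the other face and the new C-5–C(=O) bond ends up trans to that methyl. The regiochemistry needed (CO on the disubstituted alkene carbon, methyl beside CO) is secured by the allyl stabilisation at the spiro carbon and by the usual placement of the larger alkyne substituent next to the carbonyl, while the s-trans geometry excludes a competing [4+2] cycloaddition.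

Step 6
Reactants: 9 (5R,10S)-2,10-dimethyl-7-(propan-2-yl)spiro[4.5]deca-2,6-dien-1-one
Product: 10 triethyl{[(5R,10S)-2,10-dimethyl-7-(propan-2-yl)spiro[4.5]deca-1,6-dien-1-yl]oxy}silane
Conditions: RhCl(PPh3)3 (1 mol %), Et3SiH, benzene, 50 °C
Reagents that add atoms: triethylsilane, CC[SiH](CC)CC
Why: Rhodium-catalysed 1,4-hydrosilylation of the enone with a monohydrosilane should deliver hydride to C-3 and silicon to oxygen, giving the tetrasubstituted silyl enol ether as the only regioisomer and leaving the trisubstituted ring alkene untouched.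

Step 7
Reactants: 11 2,4,6-trihydroxybenzaldehyde
Product: 12 2,4,6-tris[(tert-butoxycarbonyl)oxy]benzaldehyde
Conditions: Boc2O (3.3 equiv), DMAP (cat.), i-Pr2NEt, THF, 0 °C → rt
Reagents that add atoms: di-tert-butyl dicarbonate, CC(C)(C)OC(=O)OC(=O)OC(C)(C)C
Why: DMAP-catalysed O-acylation should convert all three phenols into tert-butyl carbonates, the ortho carbonate later serving as the internal leaving group for quinone methide generation.

Step 8
Reactants: 10 triethyl{[(5R,10S)-2,10-dimethyl-7-(propan-2-yl)spiro[4.5]deca-1,6-dien-1-yl]oxy}silane; 12 2,4,6-tris[(tert-butoxycarbonyl)oxy]benzaldehyde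
Product: 14 di-tert-butyl [(1R,3a′R,6S,9′S,9a′R)-6,9a′-dimethyl-9′-(2-methylpropyl)-3-(propan-2-yl)-3a′-(triethylsilyloxy)-1′,2′,9′,9a′-tetrahydro-3a′H-spiro[cyclohex-2-ene-1,3′-cyclopenta[b]chromene]-6′,8′-diyl] dicarbonate, via ortho-quinone methide 13 (not isolated)
Conditions: i-BuMgBr, Et2O/THF, −78 °C → rt (12 and the Grignard reagent in excess over 10)
Reagents that add atoms: isobutylmagnesium bromide, CC(C)C[Mg]Br
Why: Grignard addition, carbonate migration to the benzylic alkoxide and β-elimination should generate the (E)-ortho-quinone methide 13, which undergoes an inverse-electron-demand hetero-Diels–Alder reaction with the enol ether: attack on the cyclopentene face syn to the ring CH= and anti to C-6 with its methyl sets C-9a′, suprafacial addition gives the cis-fused ketal, and the siloxy-endo transition state places the isobutyl group cis to the 9a′-methyl, setting C-9′.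

Step 9
Reactants: 14 di-tert-butyl [(1R,3a′R,6S,9′S,9a′R)-6,9a′-dimethyl-9′-(2-methylpropyl)-3-(propan-2-yl)-3a′-(triethylsilyloxy)-1′,2′,9′,9a′-tetrahydro-3a′H-spiro[cyclohex-2-ene-1,3′-cyclopenta[b]chromene]-6′,8′-diyl] dicarbonate
Product: 19 (1R,3a′S,6S,9′R,9a′R)-6,9a′-dimethyl-9′-(2-methylpropyl)-3-(propan-2-yl)-1′,2′,9′,9a′-tetrahydro-3a′H-spiro[cyclohex-2-ene-1,3′-cyclopenta[b]chromene]-6′,8′-diol, via keto-phenol 15 (not isolated), via tosylhydrazone 16 (not isolated), via diazoalkane 17 (not isolated), via bis-carbonate chroman 18 (not isolated)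
Conditions: TsNHNH2, PPTS (cat.), 1,4-dioxane, 80 °C; then K2CO3, 110 °C; then MeOH, 60 °C
Reagents that add atoms: none
Why: Acid should unmask the hindered ketone, which condenses to the tosylhydrazone; base then generates the diazoalkane (Bamford–Stevens reaction), which is protonated by and collapses with the neighbouring phenol (reductive etherification of a tosylhydrazone, here intramolecular), so that the tethered oxygen can reach C-3a′ only from the face of C-9′, which sets the cis ring fusion with hydrogen on the methyl face, and methanolysis finally removes the two carbonates.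

Step 10
Reactants: 19 (1R,3a′S,6S,9′R,9a′R)-6,9a′-dimethyl-9′-(2-methylpropyl)-3-(propan-2-yl)-1′,2′,9′,9a′-tetrahydro-3a′H-spiro[cyclohex-2-ene-1,3′-cyclopenta[b]chromene]-6′,8′-diol
Product: 20 (1R,3a′S,6S,9′R,9a′R)-6′,8′-dihydroxy-6,9a′-dimethyl-9′-(2-methylpropyl)-3-(propan-2-yl)-1′,2′,9′,9a′-tetrahydro-3a′H-spiro[cyclohex-2-ene-1,3′-cyclopenta[b]chromene]-5′,7′-dicarbaldehyde
Conditions: Cl2CHOMe, TiCl4, CH2Cl2, −78 → 0 °C; then aq. HCl
Reagents that add atoms: dichloromethyl methyl ether, COC(Cl)Cl; water, O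
Why: Twofold Rieche formylation (electrophilic aromatic substitution by the TiCl4-activated dichloromethyl ether at the only two free ring positions, each ortho/para to three oxygens, then hydrolysis) should give the dialdehyde at low temperature without affecting any stereocentre.

**Compound list**

1 | (S)-pulegone, (5S)-5-methyl-2-(propan-2-ylidene)cyclohexan-1-one | C[C@H]1CCC(=C(C)C)C(=O)C1 | starting material
2 | (5S,6S)-6-[(dimethylamino)methyl]-5-methyl-2-(propan-2-ylidene)cyclohexan-1-one | C[C@H]1CCC(=C(C)C)C(=O)[C@@H]1CN(C)C | intermediate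
3 | lithium (5S,6S)-6-[(dimethylamino)methyl]-5-methyl-2-(propan-2-yl)cyclohex-1-en-1-olate | C[C@H]1CCC(C(C)C)=C([O-])[C@@H]1CN(C)C.[Li+] | intermediate
4 | (5S,6S)-6-[(dimethylamino)methyl]-5-methyl-2-(propan-2-yl)cyclohex-1-en-1-yl trifluoromethanesulfonate | C[C@H]1CCC(C(C)C)=C(OS(=O)(=O)C(F)(F)F)[C@@H]1CN(C)C | intermediate
5 | N,N-dimethyl-1-[(1R,6S)-6-methyl-3-(propan-2-yl)cyclohex-2-en-1-yl]methanamine | C[C@H]1CCC(C(C)C)=C[C@@H]1CN(C)C | intermediate
6 | N,N-dimethyl-1-[(1R,6S)-6-methyl-3-(propan-2-yl)cyclohex-2-en-1-yl]methanamine N-oxide | C[C@H]1CCC(C(C)C)=C[C@@H]1C[N+](C)(C)[O-] | intermediate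
7 | (4S)-4-methyl-3-methylidene-1-(propan-2-yl)cyclohex-1-ene | C=C1C=C(C(C)C)CC[C@@H]1C | intermediate
8 | propyne | CC#C | starting material
9 | (5R,10S)-2,10-dimethyl-7-(propan-2-yl)spiro[4.5]deca-2,6-dien-1-one (carbonyl trans to the C-10 methyl across the cyclohexene) | CC1=CC[C@]2(C1=O)C=C(C(C)C)CC[C@@H]2C | intermediate
10 | triethyl{[(5R,10S)-2,10-dimethyl-7-(propan-2-yl)spiro[4.5]deca-1,6-dien-1-yl]oxy}silane | CC1=C(O[Si](CC)(CC)CC)[C@@]2(CC1)C=C(C(C)C)CC[C@@H]2C | intermediate
11 | 2,4,6-trihydroxybenzaldehyde | O=Cc1c(O)cc(O)cc1O | starting material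
12 | 2,4,6-tris[(tert-butoxycarbonyl)oxy]benzaldehyde | O=Cc1c(OC(=O)OC(C)(C)C)cc(OC(=O)OC(C)(C)C)cc1OC(=O)OC(C)(C)C | intermediate
13 | (6E)-3,5-bis[(tert-butoxycarbonyl)oxy]-6-(3-methylbutylidene)cyclohexa-2,4-dien-1-one | CC(C)C/C=C1/C(=O)C=C(OC(=O)OC(C)(C)C)C=C1OC(=O)OC(C)(C)C | intermediate
14 | di-tert-butyl [(1R,3a′R,6S,9′S,9a′R)-6,9a′-dimethyl-9′-(2-methylpropyl)-3-(propan-2-yl)-3a′-(triethylsilyloxy)-1′,2′,9′,9a′-tetrahydro-3a′H-spiro[cyclohex-2-ene-1,3′-cyclopenta[b]chromene]-6′,8′-diyl] dicarbonate (cis-fused ketal, siloxy cis to the 9a′-methyl, other centres arranged as in 20) | CC(C)C[C@H]1c2c(OC(=O)OC(C)(C)C)cc(OC(=O)OC(C)(C)C)cc2O[C@@]2(O[Si](CC)(CC)CC)[C@]1(C)CC[C@@]21C=C(C(C)C)CC[C@@H]1C | intermediate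
15 | (2R,5R,10S)-2-[(1S)-1-{2,4-bis[(tert-butoxycarbonyl)oxy]-6-hydroxyphenyl}-3-methylbutyl]-2,10-dimethyl-7-(propan-2-yl)spiro[4.5]dec-6-en-1-one | CC(C)C[C@@H](c1c(O)cc(OC(=O)OC(C)(C)C)cc1OC(=O)OC(C)(C)C)[C@@]1(C)CC[C@]2(C1=O)C=C(C(C)C)CC[C@@H]2C | intermediate
16 | 4-methylbenzenesulfonohydrazone of 15 at C-1 (C=N geometry not defined; benzylic centre now 1R by priority change, same spatial arrangement) | CC(C)C[C@@H](c1c(O)cc(OC(=O)OC(C)(C)C)cc1OC(=O)OC(C)(C)C)[C@@]1(C)CC[C@]2(C1=NNS(=O)(=O)c1ccc(C)cc1)C=C(C(C)C)CC[C@@H]2C | intermediate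
17 | 1-diazo analogue of 15 (C-1 carbonyl replaced by C=N2) | CC(C)C[C@@H](c1c(O)cc(OC(=O)OC(C)(C)C)cc1OC(=O)OC(C)(C)C)[C@@]1(C)CC[C@]2(C1=[N+]=[N-])C=C(C(C)C)CC[C@@H]2C | intermediate
18 | di-tert-butyl [(1R,3a′S,6S,9′R,9a′R)-6,9a′-dimethyl-9′-(2-methylpropyl)-3-(propan-2-yl)-1′,2′,9′,9a′-tetrahydro-3a′H-spiro[cyclohex-2-ene-1,3′-cyclopenta[b]chromene]-6′,8′-diyl] dicarbonate | CC(C)C[C@H]1c2c(OC(=O)OC(C)(C)C)cc(OC(=O)OC(C)(C)C)cc2O[C@H]2[C@]1(C)CC[C@@]21C=C(C(C)C)CC[C@@H]1C | intermediate
19 | (1R,3a′S,6S,9′R,9a′R)-6,9a′-dimethyl-9′-(2-methylpropyl)-3-(propan-2-yl)-1′,2′,9′,9a′-tetrahydro-3a′H-spiro[cyclohex-2-ene-1,3′-cyclopenta[b]chromene]-6′,8′-diol | CC(C)C[C@H]1c2c(O)cc(O)cc2O[C@H]2[C@]1(C)CC[C@@]21C=C(C(C)C)CC[C@@H]1C | intermediate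
20 | (1R,3a′S,6S,9′R,9a′R)-6′,8′-dihydroxy-6,9a′-dimethyl-9′-(2-methylpropyl)-3-(propan-2-yl)-1′,2′,9′,9a′-tetrahydro-3a′H-spiro[cyclohex-2-ene-1,3′-cyclopenta[b]chromene]-5′,7′-dicarbaldehyde (CNP0121396.2; cis-fused rings B/C, O-4′ and C-9′ on the cyclopentane face syn to the cyclohexene CH=, isobutyl cis to the 9a′-methyl) | CC(C)C[C@H]1c2c(O)c(C=O)c(O)c(C=O)c2O[C@H]2[C@]1(C)CC[C@@]21C=C(C(C)C)CC[C@@H]1C | target

**Step count and risks**

Total step count: 10. Longest linear sequence: 9 steps (steps 1–6 and 8–10, from 1).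

Most likely to fail:

1. Step 5. The oxidative cyclisation may not start on a diene that cannot chelate rhodium in an s-cis form; propyne may oligomerise instead, or the rhodacycle may lose a β-hydrogen from C-10. Fallback with known chemistry, closing the same bond by ring-closing metathesis. It sets out from 7. Hydroboration–oxidation (9-BBN; NaOH, H2O2) would give [(1S,6S)-6-methyl-3-(propan-2-yl)cyclohex-2-en-1-yl]methanol F1. Swern oxidation would give (1S,6S)-6-methyl-3-(propan-2-yl)cyclohex-2-ene-1-carbaldehyde F2, and Wittig methylenation (Ph3P=CH2) the 1,4-diene (3S,4S)-3-ethenyl-4-methyl-1-(propan-2-yl)cyclohex-1-ene F3. Metalation of the doubly allylic C–H (n-BuLi/KOt-Bu) and formylation of the pentadienyl anion at its central carbon with DMF, anti to the neighbouring methyl, would give (1R,6S)-1-ethenyl-6-methyl-3-(propan-2-yl)cyclohex-2-ene-1-carbaldehyde F4. Crotylation with (E)-crotylboronic acid pinacol ester would give 1-[(1R,6S)-1-ethenyl-6-methyl-3-(propan-2-yl)cyclohex-2-en-1-yl]-2-methylbut-3-en-1-ol F5. Ring-closing metathesis with the second-generation Grubbs catalyst would form the C-3–C-4 bond and give (5S,10S)-2,10-dimethyl-7-(propan-2-yl)spiro[4.5]deca-3,6-dien-1-ol F6. Dess–Martin oxidation would give (5S,10S)-2,10-dimethyl-7-(propan-2-yl)spiro[4.5]deca-3,6-dien-1-one F7, which DBU should isomerise into conjugation; the route is rejoined at 9.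

2. Step 9. Condensation at a carbonyl flanked by two quaternary carbons may stall, and loss of dinitrogen may be accompanied by a 1,2-alkyl or alkenyl shift before the phenol captures C-3a′. Fallback that forms the aryl C–O bond instead, with retention at the carbinol carbon. It sets out from 14. TBAF (THF, 0 °C) unmasks keto-phenol 15, and NaBH4 (MeOH, 0 °C) should deliver hydride anti to the bulky 1-aryl-3-methylbutyl group to give the ring-opened hydroxy-phenol, the C-1 alcohol of 15 with hydroxyl syn to the benzylic carbon F9. PhNTf2/Et3N would convert the free phenol into the corresponding aryl trifluoromethanesulfonate F10. Intramolecular C–O coupling (Pd(OAc)2, 2-(di-tert-butylphosphino)-1,1′-binaphthyl, Cs2CO3, toluene, 80 °C) would then close the pyran. The route is rejoined at 18, which K2CO3/MeOH converts into 19.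

3. Step 8. Cycloaddition of the tetrasubstituted, neopentyl-type enol ether may be slow enough for the quinone methide to oligomerise, and endo or facial selectivity may erode to give the C-9′ epimer. Fallback by stepwise anionic conjugate addition. It sets out from 10. MeLi (THF, 0 °C) would liberate lithium (5R,10S)-2,10-dimethyl-7-(propan-2-yl)spiro[4.5]deca-1,6-dien-1-olate F8, which is added at −78 °C to quinone methide 13 generated from 12 and i-BuMgBr as before. Michael addition on the same enolate face and protonation would give keto-phenol 15, where the route is rejoined as the first intermediate of step 9.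

**Further compounds**

F1 | step 5 | [(1S,6S)-6-methyl-3-(propan-2-yl)cyclohex-2-en-1-yl]methanol | C[C@H]1CCC(C(C)C)=C[C@H]1CO
F2 | step 5 | (1S,6S)-6-methyl-3-(propan-2-yl)cyclohex-2-ene-1-carbaldehyde | C[C@H]1CCC(C(C)C)=C[C@H]1C=O
F3 | step 5 | (3S,4S)-3-ethenyl-4-methyl-1-(propan-2-yl)cyclohex-1-ene | C[C@H]1CCC(C(C)C)=C[C@H]1C=C
F4 | step 5 | (1R,6S)-1-ethenyl-6-methyl-3-(propan-2-yl)cyclohex-2-ene-1-carbaldehyde | C=C[C@]1(C=O)C=C(C(C)C)CC[C@@H]1C
F5 | step 5 | 1-[(1R,6S)-1-ethenyl-6-methyl-3-(propan-2-yl)cyclohex-2-en-1-yl]-2-methylbut-3-en-1-ol (mixture at the two side-chain centres) | C=C[C@]1(C(O)C(C)C=C)C=C(C(C)C)CC[C@@H]1C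
F6 | step 5 | (5S,10S)-2,10-dimethyl-7-(propan-2-yl)spiro[4.5]deca-3,6-dien-1-ol (mixture at C-1 and C-2) | CC1C=C[C@]2(C1O)C=C(C(C)C)CC[C@@H]2C
F7 | step 5 | (5S,10S)-2,10-dimethyl-7-(propan-2-yl)spiro[4.5]deca-3,6-dien-1-one (mixture at C-2) | CC1C=C[C@]2(C1=O)C=C(C(C)C)CC[C@@H]2C
F8 | step 8 | lithium (5R,10S)-2,10-dimethyl-7-(propan-2-yl)spiro[4.5]deca-1,6-dien-1-olate | CC1=C([O-])[C@@]2(CC1)C=C(C(C)C)CC[C@@H]2C.[Li+]
F9 | step 9 | C-1 alcohol of 15, hydroxyl syn to the benzylic carbon (1S at the carbinol carbon) | CC(C)C[C@@H](c1c(O)cc(OC(=O)OC(C)(C)C)cc1OC(=O)OC(C)(C)C)[C@@]1(C)CC[C@]2([C@H]1O)C=C(C(C)C)CC[C@@H]2C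
F10 | step 9 | aryl trifluoromethanesulfonate of F9 (phenol OH replaced by OSO2CF3) | CC(C)C[C@@H](c1c(OS(=O)(=O)C(F)(F)F)cc(OC(=O)OC(C)(C)C)cc1OC(=O)OC(C)(C)C)[C@@]1(C)CC[C@]2([C@H]1O)C=C(C(C)C)CC[C@@H]2C
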